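**Retrosynthetic overview**
1. The tertiary aroyl ester (C4–O bond and C4 stereocentre) is made last. A cobalt hydride adds H• to a C3=C4 isopropyl alkene, the neighbouring C6 aroyl ester captures the C4 cation, and hydrolysis of the dioxanylium ion leaves the acyl group on O4 and frees O6.
2. The isopropyl alkene comes from an alkenyl triflate by Negishi coupling. The C9 ketone comes from allylic C–H oxidation, done while the triflate keeps the five-membered-ring alkene inert.
3. The seven-membered ring is closed second, by ring-closing metathesis at C7=C8.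
4. The five-membered ring is bought as 3-methylcyclopentenone. C1, C5 and C6 are set in one asymmetric conjugate addition/aldol operation with a homomethallyl Grignard reagent and acrolein.

**Numbering and assumptions**
- Daucane numbering is used: C1 quaternary C(CH3), C2/C3 CH2, C4 C(O)(i-Pr), C5 ring-fusion CH, C6 carbinol, C7=C8(CH3), C9 C=O, C10 CH2. The target is (1R,4R,5S,6S): trans-fused, 4β-O, 6α-OH.
- The sense of induction in step 1 is fixed by the choice of ligand antipode; both are available from D- or L-leucinol.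
- Acid 10 is treated as a catalogue compound.

**Step 1**
Reactants: 1 3-methylcyclopent-2-en-1-one; 2 4-bromo-2-methylbut-1-ene; 3 acrolein (prop-2-enal)
Product: 6 (2S,3S)-2-[(1S)-1-hydroxyprop-2-en-1-yl]-3-methyl-3-(3-methylbut-3-en-1-yl)cyclopentan-1-one, via Grignard reagent 4 (not isolated), via magnesium enolate 5 (not isolated)
Conditions: 2, Mg, Et2O, reflux; Cu(OTf)2 (3 mol %), leucinol-derived N-mesityl-N'-(1-hydroxy-4-methylpent-2-yl)imidazolinium PF6 salt (4 mol %), Et2O, −30 °C, slow addition of 1; 3 (2 equiv), −78 °C; aq NH4Cl; chromatography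
Reagents that add atoms: none
Why: Copper–NHC-catalysed asymmetric conjugate addition sets the quaternary C1 by ligand control, and the regiodefined (E)-configured cyclic magnesium enolate then adds to acrolein through a Zimmerman–Traxler aldol transition state on the face anti to the longer C1 chain, giving the trans C1/C5 and anti C5/C6 relationships of the target.

**Step 2**
Reactants: 6 (2S,3S)-2-[(1S)-1-hydroxyprop-2-en-1-yl]-3-methyl-3-(3-methylbut-3-en-1-yl)cyclopentan-1-one
Product: 9 (4S,5S)-5-[(1S)-1-hydroxyprop-2-en-1-yl]-4-methyl-4-(3-methylbut-3-en-1-yl)cyclopent-1-en-1-yl trifluoromethanesulfonate, via TMS ether 7 (not isolated), via TMS-protected alkenyl triflate 8 (not isolated)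
Conditions: TMSCl, Et3N, THF, 0 °C, filter; KHMDS, THF, −78 °C, then PhNTf2, −78 → 0 °C; 1 M HCl, THF, 0 °C
Reagents that add atoms: N-phenylbis(trifluoromethanesulfonimide), O=S(=O)(N(c1ccccc1)S(=O)(=O)C(F)(F)F)C(F)(F)F; chlorotrimethylsilane, C[Si](C)(C)Cl (its silyl group is present only in 7 and 8)
Why: Transient silylation blocks retro-aldol chemistry, kinetic deprotonation takes the unhindered C3 methylene rather than the crowded C5 methine, and O-sulfonylation (enol triflate synthesis) fixes the C3=C4 double bond without touching a stereocentre.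

**Step 3**
Reactants: 9 (4S,5S)-5-[(1S)-1-hydroxyprop-2-en-1-yl]-4-methyl-4-(3-methylbut-3-en-1-yl)cyclopent-1-en-1-yl trifluoromethanesulfonate; 10 4-[(tert-butyldimethylsilyl)oxy]benzoic acid
Product: 11 (1S)-1-[(1S,2S)-2-methyl-2-(3-methylbut-3-en-1-yl)-5-{[(trifluoromethyl)sulfonyl]oxy}cyclopent-4-en-1-yl]prop-2-en-1-yl 4-[(tert-butyldimethylsilyl)oxy]benzoate
Conditions: DCC, DMAP (20 mol %), CH2Cl2, 0 °C → rt
Reagents that add atoms: none
Why: Steglich esterification acylates the only free hydroxyl with retention at C6, and because the ketone is already masked as the alkenyl triflate no E1cB loss of the acyloxy group can occur.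

**Step 4**
Reactants: 11 (1S)-1-[(1S,2S)-2-methyl-2-(3-methylbut-3-en-1-yl)-5-{[(trifluoromethyl)sulfonyl]oxy}cyclopent-4-en-1-yl]prop-2-en-1-yl 4-[(tert-butyldimethylsilyl)oxy]benzoate
Product: 12 (3aS,8S,8aS)-3a,6-dimethyl-1-{[(trifluoromethyl)sulfonyl]oxy}-3,3a,4,5,8,8a-hexahydroazulen-8-yl 4-[(tert-butyldimethylsilyl)oxy]benzoate
Conditions: second-generation Hoveyda–Grubbs catalyst (5 mol %), toluene (2 mM), 80 °C, argon sparge
Reagents that add atoms: none
Why: Ring-closing metathesis joins the vinyl group and the 1,1-disubstituted alkene, held trans on the cyclopentene, into the trisubstituted C7=C8 alkene of the seven-membered ring, while the electron-poor alkenyl triflate is inert to ruthenium carbenes.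

**Step 5**
Reactants: 12 (3aS,8S,8aS)-3a,6-dimethyl-1-{[(trifluoromethyl)sulfonyl]oxy}-3,3a,4,5,8,8a-hexahydroazulen-8-yl 4-[(tert-butyldimethylsilyl)oxy]benzoate
Product: 13 (3aR,8S,8aS)-3a,6-dimethyl-5-oxo-1-{[(trifluoromethyl)sulfonyl]oxy}-3,3a,4,5,8,8a-hexahydroazulen-8-yl 4-[(tert-butyldimethylsilyl)oxy]benzoate
Conditions: Rh2(cap)4 (dirhodium tetrakis(caprolactamate), 1 mol %), t-BuOOH (70 % aq, 5 equiv), NaHCO3, CH2Cl2, rt → 40 °C
Reagents that add atoms: tert-butyl hydroperoxide, CC(C)(C)OO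
Why: Radical allylic C–H oxidation attacks the one free methylene next to the only electron-rich alkene (C9), because C6–H is deactivated by its acyloxy group and the five-membered-ring alkene by its triflate, so the 2-methylcycloheptenone forms.

**Step 6**
Reactants: 13 (3aR,8S,8aS)-3a,6-dimethyl-5-oxo-1-{[(trifluoromethyl)sulfonyl]oxy}-3,3a,4,5,8,8a-hexahydroazulen-8-yl 4-[(tert-butyldimethylsilyl)oxy]benzoate
Product: 14 (3aR,8S,8aR)-3a,6-dimethyl-5-oxo-1-(propan-2-yl)-3,3a,4,5,8,8a-hexahydroazulen-8-yl 4-[(tert-butyldimethylsilyl)oxy]benzoate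
Conditions: i-PrZnBr (1.5 equiv), Pd(OAc)2 (3 mol %), CPhos (6 mol %), LiCl, THF/toluene, 0 °C → rt
Reagents that add atoms: isopropylzinc bromide, CC(C)[Zn]Br
Why: In this Negishi cross-coupling, zerovalent palladium inserts into the alkenyl C–OTf bond much faster than it ionises the hindered allylic benzoate, the organozinc halide tolerates ester and enone, and CPhos speeds reductive elimination so the secondary alkyl group does not isomerise to n-propyl.

**Step 7**
Reactants: 14 (3aR,8S,8aR)-3a,6-dimethyl-5-oxo-1-(propan-2-yl)-3,3a,4,5,8,8a-hexahydroazulen-8-yl 4-[(tert-butyldimethylsilyl)oxy]benzoate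
Product: 17 (1R,3aR,8S,8aS)-8-hydroxy-3a,6-dimethyl-5-oxo-1-(propan-2-yl)-1,2,3,3a,4,5,8,8a-octahydroazulen-1-yl 4-hydroxybenzoate, via dioxanylium triflate 15 (not isolated), via O-TBS ester 16 (not isolated)
Conditions: [N,N'-bis(3,5-di-tert-butylsalicylidene)-1,2-cyclohexanediaminato]cobalt (5 mol %), N-fluoro-2,4,6-trimethylpyridinium triflate (2 equiv), PhSiH3 (2 equiv), PhCF3, 0 °C; ice-cold aq NaHCO3, 10 min; crude in THF, TBAF/AcOH (1:1, 1.2 equiv), 0 °C
Reagents that add atoms: water, O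
Why: Proposed new method: a cobalt hydride formed from the salen complex, the N-fluoropyridinium oxidant and PhSiH3 transfers H• to the less substituted C3 of the electron-rich trisubstituted alkene (the enone alkene can only give an α-keto radical that cannot be oxidised to a cation and reverts by back-transfer), the tertiary C4 radical is oxidised to a cation equivalent and is captured through a chair six-membered transition state by the carbonyl oxygen of the C6 aroyl ester, which can reach only the β face because C6 is the β substituent of C5 and O6 lies gauche to C4, so the new C4–O bond and the (4R) centre are dictated by C5/C6, then water adds to the 2-aryl-1,3-dioxan-2-ylium ion 15 and under mildly basic quench the hemi-orthoester expels the less basic, enone-activated secondary C6 alkoxide so that the acyl group remains on the tertiary oxygen with the C6–O bond untouched, and buffered fluoride frees the phenol without acyl migration; the closest known reaction types are cobalt-salen hydrogen-atom-transfer/radical-polar-crossover hydroalkoxylations, lactonisations and amide- or carbamate-oxygen cyclisations of alkenes, and the acyloxonium hydrolysis of the Woodward cis-hydroxylation.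

**Compound list**
1 | 3-methylcyclopent-2-en-1-one | CC1=CC(=O)CC1 | starting material
2 | 4-bromo-2-methylbut-1-ene | CC(=C)CCBr | starting material
3 | acrolein (prop-2-enal) | C=CC=O | starting material
4 | (3-methylbut-3-en-1-yl)magnesium bromide | CC(=C)CC[Mg]Br | intermediate
5 | bromomagnesium (3S)-3-methyl-3-(3-methylbut-3-en-1-yl)cyclopent-1-en-1-olate | C=C(C)CC[C@@]1(C)CCC(O[Mg]Br)=C1 | intermediate
6 | (2S,3S)-2-[(1S)-1-hydroxyprop-2-en-1-yl]-3-methyl-3-(3-methylbut-3-en-1-yl)cyclopentan-1-one | C=C[C@H](O)[C@@H]1[C@](C)(CCC1=O)CCC(C)=C | intermediate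
7 | (2S,3S)-3-methyl-3-(3-methylbut-3-en-1-yl)-2-[(1S)-1-(trimethylsilyloxy)prop-2-en-1-yl]cyclopentan-1-one | C=C[C@H](O[Si](C)(C)C)[C@@H]1[C@](C)(CCC1=O)CCC(C)=C | intermediate
8 | (4S,5S)-4-methyl-4-(3-methylbut-3-en-1-yl)-5-[(1S)-1-(trimethylsilyloxy)prop-2-en-1-yl]cyclopent-1-en-1-yl trifluoromethanesulfonate | C=C[C@H](O[Si](C)(C)C)[C@@H]1[C@](C)(CC=C1OS(=O)(=O)C(F)(F)F)CCC(C)=C | intermediate
9 | (4S,5S)-5-[(1S)-1-hydroxyprop-2-en-1-yl]-4-methyl-4-(3-methylbut-3-en-1-yl)cyclopent-1-en-1-yl trifluoromethanesulfonate | C=C[C@H](O)[C@@H]1[C@](C)(CC=C1OS(=O)(=O)C(F)(F)F)CCC(C)=C | intermediate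
10 | 4-[(tert-butyldimethylsilyl)oxy]benzoic acid | OC(=O)c1ccc(O[Si](C)(C)C(C)(C)C)cc1 | starting material
11 | (1S)-1-[(1S,2S)-2-methyl-2-(3-methylbut-3-en-1-yl)-5-{[(trifluoromethyl)sulfonyl]oxy}cyclopent-4-en-1-yl]prop-2-en-1-yl 4-[(tert-butyldimethylsilyl)oxy]benzoate | C=C[C@H](OC(=O)c1ccc(O[Si](C)(C)C(C)(C)C)cc1)[C@@H]1[C@](C)(CC=C1OS(=O)(=O)C(F)(F)F)CCC(C)=C | intermediate
12 | (3aS,8S,8aS)-3a,6-dimethyl-1-{[(trifluoromethyl)sulfonyl]oxy}-3,3a,4,5,8,8a-hexahydroazulen-8-yl 4-[(tert-butyldimethylsilyl)oxy]benzoate | CC1=C[C@H](OC(=O)c2ccc(O[Si](C)(C)C(C)(C)C)cc2)[C@@H]2[C@](C)(CC=C2OS(=O)(=O)C(F)(F)F)CC1 | intermediate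
13 | (3aR,8S,8aS)-3a,6-dimethyl-5-oxo-1-{[(trifluoromethyl)sulfonyl]oxy}-3,3a,4,5,8,8a-hexahydroazulen-8-yl 4-[(tert-butyldimethylsilyl)oxy]benzoate | CC1=C[C@H](OC(=O)c2ccc(O[Si](C)(C)C(C)(C)C)cc2)[C@@H]2[C@](C)(CC=C2OS(=O)(=O)C(F)(F)F)CC1=O | intermediate
14 | (3aR,8S,8aR)-3a,6-dimethyl-5-oxo-1-(propan-2-yl)-3,3a,4,5,8,8a-hexahydroazulen-8-yl 4-[(tert-butyldimethylsilyl)oxy]benzoate | CC1=C[C@H](OC(=O)c2ccc(O[Si](C)(C)C(C)(C)C)cc2)[C@@H]2[C@](C)(CC=C2C(C)C)CC1=O | intermediate
15 | 2-{4-[(tert-butyldimethylsilyl)oxy]phenyl}-1,3-dioxan-2-ylium triflate spanning O4 (β) and O6 (α) of the (1R,4R,5S,6S)-dauc-7-en-9-one core | CC1=C[C@H]([O+]=3)[C@@H]2[C@](C)(CC[C@@]2(OC=3c2ccc(O[Si](C)(C)C(C)(C)C)cc2)C(C)C)CC1=O.[O-]S(=O)(=O)C(F)(F)F | intermediate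
16 | (1R,3aR,8S,8aS)-8-hydroxy-3a,6-dimethyl-5-oxo-1-(propan-2-yl)-1,2,3,3a,4,5,8,8a-octahydroazulen-1-yl 4-[(tert-butyldimethylsilyl)oxy]benzoate | CC1=C[C@H](O)[C@@H]2[C@](C)(CC[C@@]2(OC(=O)c2ccc(O[Si](C)(C)C(C)(C)C)cc2)C(C)C)CC1=O | intermediate
17 | (1R,3aR,8S,8aS)-8-hydroxy-3a,6-dimethyl-5-oxo-1-(propan-2-yl)-1,2,3,3a,4,5,8,8a-octahydroazulen-1-yl 4-hydroxybenzoate (CNP0153637.1) | CC1=C[C@H](O)[C@@H]2[C@](C)(CC[C@@]2(OC(=O)c2ccc(O)cc2)C(C)C)CC1=O | target

**Total step count:** 7. **Longest linear sequence:** 7 (1 → 17).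

**Steps most likely to fail**

**Step 7 (the new method).**
- Risks: hydrogen-atom transfer to the enone; elimination or hydride shift of the C4 cation before capture; collapse of the hemi-orthoester to the more stable secondary ester.
- Fallback (known chemistry only, sets out from 6, comes back at 17):
  - i-PrMgCl/CeCl3 in THF at −78 °C adds to the ketone of 6 from the α face, anti to the C5 side chain, to give (1R,2S,3S)-2-[(1S)-1-hydroxyprop-2-en-1-yl]-3-methyl-3-(3-methylbut-3-en-1-yl)-1-(propan-2-yl)cyclopentan-1-ol F1.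
  - Ring-closing metathesis as in step 4 gives dauc-7-ene-4β,6α-diol F2.
  - TESCl/imidazole silylates only the secondary hydroxyl to give the 6-O-triethylsilyl ether F3.
  - The tertiary alcohol is esterified with 10 under Sc(OTf)3/DMAP/diisopropylcarbodiimide conditions. No alkoxide is formed, so the silyl group does not migrate. This gives the 4-O-aroyl 6-O-triethylsilyl daucene F4.
  - Allylic oxidation as in step 5 gives the corresponding 9-ketone F5.
  - TBAF/AcOH removes both silyl groups to deliver 17.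

**Step 1.**
- Risks: enantioselectivity of Grignard additions to the five-membered enone; diastereoselectivity of the aldol at a hindered enolate.
- Fallback (sets out from 4, comes back at 6); the roles of ring substituent and nucleophile are exchanged:
  - 4 is added to commercial 3-ethoxycyclopent-2-en-1-one, and acid work-up gives 3-(3-methylbut-3-en-1-yl)cyclopent-2-en-1-one F6.
  - Me3Al with Cu(OTf)2 and a chiral sulfonate-bearing NHC–silver complex transfers methyl to the β carbon.
  - The aluminium enolate is trapped with TMSOTf as (3S)-3-methyl-3-(3-methylbut-3-en-1-yl)-1-(trimethylsilyloxy)cyclopent-1-ene F7, which can be purified and checked for ee.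
  - MeLi regenerates the lithium enolate, which adds to 3 at −78 °C to give 6.

**Step 5.**
- Risks: trapping of the allyl radical at C7 instead of C9; over-oxidation; attack at the C14 methyl.
- Fallback (sets out from 11, comes back at 13); the oxygen is installed before ring closure:
  - SeO2 (cat.)/t-BuOOH hydroxylates the methylene of the 1,1-disubstituted alkene of 11 (methylene is favoured over methyl, and the alkene position is retained by the ene/[2,3] sequence) to give the C9 allylic alcohol F8 as an epimer mixture.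
  - Dess–Martin periodinane gives the isopropenyl ketone F9.
  - Ring-closing metathesis of the vinyl group with the isopropenyl ketone closes the 2-methylcycloheptenone 13 directly.

**Further compounds**
F1 | step 7 | (1R,2S,3S)-2-[(1S)-1-hydroxyprop-2-en-1-yl]-3-methyl-3-(3-methylbut-3-en-1-yl)-1-(propan-2-yl)cyclopentan-1-ol | C=C[C@H](O)[C@@H]1[C@](C)(CC[C@@]1(O)C(C)C)CCC(C)=C
F2 | step 7 | dauc-7-ene-4β,6α-diol, (1R,3aS,8S,8aS)-3a,6-dimethyl-1-(propan-2-yl)-1,2,3,3a,4,5,8,8a-octahydroazulene-1,8-diol | CC1=C[C@H](O)[C@@H]2[C@](C)(CC[C@@]2(O)C(C)C)CC1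
F3 | step 7 | 6-O-triethylsilyl ether of dauc-7-ene-4β,6α-diol | CC1=C[C@H](O[Si](CC)(CC)CC)[C@@H]2[C@](C)(CC[C@@]2(O)C(C)C)CC1
F4 | step 7 | 4β-{4-[(tert-butyldimethylsilyl)oxy]benzoyloxy}-6α-(triethylsilyloxy)dauc-7-ene | CC1=C[C@H](O[Si](CC)(CC)CC)[C@@H]2[C@](C)(CC[C@@]2(OC(=O)c2ccc(O[Si](C)(C)C(C)(C)C)cc2)C(C)C)CC1
F5 | step 7 | 4β-{4-[(tert-butyldimethylsilyl)oxy]benzoyloxy}-6α-(triethylsilyloxy)dauc-7-en-9-one | CC1=C[C@H](O[Si](CC)(CC)CC)[C@@H]2[C@](C)(CC[C@@]2(OC(=O)c2ccc(O[Si](C)(C)C(C)(C)C)cc2)C(C)C)CC1=O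
F6 | step 1 | 3-(3-methylbut-3-en-1-yl)cyclopent-2-en-1-one | C=C(C)CCC1=CC(=O)CC1
F7 | step 1 | (3S)-3-methyl-3-(3-methylbut-3-en-1-yl)-1-(trimethylsilyloxy)cyclopent-1-ene | C=C(C)CC[C@@]1(C)CCC(O[Si](C)(C)C)=C1
F8 | step 5 | C9 allylic alcohol of 11 (2-hydroxy-3-methylbut-3-en-1-yl side chain, epimer mixture at the new carbinol) | C=C[C@H](OC(=O)c1ccc(O[Si](C)(C)C(C)(C)C)cc1)[C@@H]1[C@](C)(CC=C1OS(=O)(=O)C(F)(F)F)CC(O)C(C)=C
F9 | step 5 | isopropenyl ketone of 11 (3-methyl-2-oxobut-3-en-1-yl side chain) | C=C[C@H](OC(=O)c1ccc(O[Si](C)(C)C(C)(C)C)cc1)[C@@H]1[C@](C)(CC=C1OS(=O)(=O)C(F)(F)F)CC(=O)C(C)=C
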